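**Retrosynthetic overview** (target locants: O1, C2H2, C3–OH, C4–aryl, C5–side chain; exocyclic carbinol carbon C1')
1. Target 12 ⇐ ketone 11: the C1' carbinol is set last by chelation-controlled reduction.
2. 11 ⇐ acyclic adduct 8: the only ring is closed late (O1–C2 bond) by hydroxyl-directed epoxidation of the enol carbamate, cyclisation and silane reduction; this also sets C3.
3. 8 ⇐ 4 + 5: the key C4–C5 bond comes from a titanated allyl carbamate acting as a homoenolate (d3) equivalent that adds to the aldehyde carbon of an aryl glyoxal, joining two normally electrophilic carbons and setting C4 and C5 together.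
4. 4 ⇐ 1 + 2: carbamoylation and cis-semihydrogenation of an aryl propargyl alcohol.

Assumption: the lithiated Z-carbamate·sparteine complex settles as one epimer and is titanated with inversion, as established for 2-butenyl carbamates; the enantiomer of sparteine is chosen so that the (S)-lithio carbamate 6 is formed.

**Route**

Step 1
Reactants: 1 3-(4-methoxyphenyl)prop-2-yn-1-ol; 2 N,N-diisopropylcarbamoyl chloride
Product: 3 3-(4-methoxyphenyl)prop-2-yn-1-yl N,N-diisopropylcarbamate
Conditions: NaH, THF, 0 °C to reflux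
Reagents that add atoms: none
Why: O-carbamoylation (nucleophilic acyl substitution) of the sodium alkoxide installs the directing, anion-stabilising carbamate needed for the later lithiation; no stereocentre is formed.

Step 2
Reactants: 3 3-(4-methoxyphenyl)prop-2-yn-1-yl N,N-diisopropylcarbamate
Product: 4 (Z)-3-(4-methoxyphenyl)prop-2-en-1-yl N,N-diisopropylcarbamate
Conditions: H2 (1 atm), Pd/CaCO3 poisoned with Pb(OAc)2, quinoline, EtOAc, rt
Reagents that add atoms: none
Why: Lindlar-type cis-semihydrogenation adds H2 syn on the poisoned palladium surface and stops at the alkene, fixing the Z geometry that later becomes the cis C4/C5 relationship.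

Step 3
Reactants: 4 (Z)-3-(4-methoxyphenyl)prop-2-en-1-yl N,N-diisopropylcarbamate; 5 2-(3,4-dimethoxyphenyl)-2-oxoacetaldehyde
Product: 8 (1Z,3S,4S)-5-(3,4-dimethoxyphenyl)-4-hydroxy-3-(4-methoxyphenyl)-5-oxopent-1-en-1-yl N,N-diisopropylcarbamate, via α-lithio carbamate sparteine complex 6 (not isolated), via allyltitanium triisopropoxide 7 (not isolated)
Conditions: n-BuLi, sparteine (the enantiomer that delivers the (3S,4S) adduct), toluene, −78 °C; Ti(OiPr)4, −78 °C; 5 (dried from its hydrate by toluene azeotrope), −78 °C; aq NH4Cl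
Reagents that add atoms: none
Why: Proposed new method: carbamate-directed α-deprotonation gives a chelated 1-oxyallyllithium·sparteine complex which, after Li-to-Ti exchange with inversion, is a homoenolate (d3) nucleophile that attacks the aldehyde carbonyl of 5 (far more electrophilic than the aryl ketone) through its γ-carbon in a Zimmerman–Traxler chair; the Z-aryl group is forced axial, giving the syn (3S,4S) adduct with a Z-enol carbamate, and the absolute sense comes from the sparteine-defined metal-bearing carbon; the closest known reaction is the Hoppe sparteine-mediated titanium homoaldol reaction of (E)- and (Z)-2-butenyl carbamates (anti from E, syn from Z), extended here to a Z-cinnamyl carbamate and an aryl glyoxal.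

Step 4
Reactants: 8 (1Z,3S,4S)-5-(3,4-dimethoxyphenyl)-4-hydroxy-3-(4-methoxyphenyl)-5-oxopent-1-en-1-yl N,N-diisopropylcarbamate
Product: 11 (3,4-dimethoxyphenyl)[(2S,3R,4S)-4-hydroxy-3-(4-methoxyphenyl)oxolan-2-yl]methanone, via epoxy carbamate 9 (not isolated), via lactol carbamate 10 (not isolated)
Conditions: mCPBA, CH2Cl2, 0 °C; then Et3SiH, BF3·OEt2, −78 to −30 °C; aq NaHCO3
Reagents that add atoms: meta-chloroperoxybenzoic acid O=C(OO)c1cccc(Cl)c1
Why: In a Henbest-type hydroxyl-directed epoxidation the Z-enol carbamate is locked by 1,3-allylic strain (allylic H in the olefin plane), so the hydrogen-bonded peracid is delivered to the face carrying the carbinol carbon, anti to the aryl group, which places the future C3–OH cis to the aryl group; BF3 then opens the epoxide at the carbamate-bearing carbon for 5-ring closure by the only free hydroxyl and ionises the anomeric carbamate to an oxocarbenium ion that Et3SiH reduces to the ring CH2 (ionic hydrogenation of a lactol derivative), the aryl ketone being kept so that no ionisable benzylic alcohol and no second hydroxyl is present.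

Step 5
Reactants: 11 (3,4-dimethoxyphenyl)[(2S,3R,4S)-4-hydroxy-3-(4-methoxyphenyl)oxolan-2-yl]methanone
Product: 12 (3S,4R,5S)-5-[(R)-(3,4-dimethoxyphenyl)(hydroxy)methyl]-4-(4-methoxyphenyl)oxolan-3-ol
Conditions: Zn(BH4)2, Et2O, −30 °C; aq NH4Cl
Reagents that add atoms: none
Why: In this Cram-chelate (chelation-controlled) reduction zinc bridges the ketone oxygen and the ring oxygen, and hydride attacks the rigid five-membered chelate from the side of the C5–H, away from the ring carbon bearing the cis aryl group, giving the erythro (1'R) carbinol.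

**Compound list**
1 | 3-(4-methoxyphenyl)prop-2-yn-1-ol | OCC#Cc1ccc(OC)cc1 | starting material
2 | N,N-diisopropylcarbamoyl chloride | CC(C)N(C(C)C)C(Cl)=O | starting material
3 | 3-(4-methoxyphenyl)prop-2-yn-1-yl N,N-diisopropylcarbamate | CC(C)N(C(C)C)C(=O)OCC#Cc1ccc(OC)cc1 | intermediate
4 | (Z)-3-(4-methoxyphenyl)prop-2-en-1-yl N,N-diisopropylcarbamate | CC(C)N(C(C)C)C(=O)OC/C=C\c1ccc(OC)cc1 | intermediate
5 | 2-(3,4-dimethoxyphenyl)-2-oxoacetaldehyde (3,4-dimethoxyphenylglyoxal; bought as the hydrate, dried before use) | O=CC(=O)c1ccc(OC)c(OC)c1 | starting material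
6 | (S)-[(Z)-1-(N,N-diisopropylcarbamoyloxy)-3-(4-methoxyphenyl)prop-2-en-1-yl]lithium, lithium carrying sparteine | [Li][C@H](OC(=O)N(C(C)C)C(C)C)/C=C\c1ccc(OC)cc1 | intermediate
7 | triisopropoxy[(1R,2Z)-1-(N,N-diisopropylcarbamoyloxy)-3-(4-methoxyphenyl)prop-2-en-1-yl]titanium | CC(C)O[Ti](OC(C)C)(OC(C)C)[C@@H](OC(=O)N(C(C)C)C(C)C)/C=C\c1ccc(OC)cc1 | intermediate
8 | (1Z,3S,4S)-5-(3,4-dimethoxyphenyl)-4-hydroxy-3-(4-methoxyphenyl)-5-oxopent-1-en-1-yl N,N-diisopropylcarbamate | CC(C)N(C(C)C)C(=O)O/C=C\[C@@H](c1ccc(OC)cc1)[C@H](O)C(=O)c1ccc(OC)c(OC)c1 | intermediate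
9 | (2R,3S)-3-[(1S,2S)-3-(3,4-dimethoxyphenyl)-2-hydroxy-1-(4-methoxyphenyl)-3-oxopropyl]oxiran-2-yl N,N-diisopropylcarbamate | COc1ccc([C@@H]([C@H](O)C(=O)c3ccc(OC)c(OC)c3)[C@@H]2O[C@@H]2OC(=O)N(C(C)C)C(C)C)cc1 | intermediate
10 | (2S,3S,4R,5S)-5-(3,4-dimethoxybenzoyl)-3-hydroxy-4-(4-methoxyphenyl)oxolan-2-yl N,N-diisopropylcarbamate | COc1ccc([C@H]2[C@@H](C(=O)c3ccc(OC)c(OC)c3)O[C@@H](OC(=O)N(C(C)C)C(C)C)[C@H]2O)cc1 | intermediate
11 | (3,4-dimethoxyphenyl)[(2S,3R,4S)-4-hydroxy-3-(4-methoxyphenyl)oxolan-2-yl]methanone | COc1ccc([C@H]2[C@@H](C(=O)c3ccc(OC)c(OC)c3)OC[C@H]2O)cc1 | intermediate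
12 | (3S,4R,5S)-5-[(R)-(3,4-dimethoxyphenyl)(hydroxy)methyl]-4-(4-methoxyphenyl)oxolan-3-ol | COc1ccc([C@H]2[C@@H]([C@H](O)c3ccc(OC)c(OC)c3)OC[C@H]2O)cc1 | target

**Totals**
Total step count: 5. Longest linear sequence: 5 (1 → 3 → 4 → 8 → 11 → 12); 5 enters convergently in step 3.

**Three steps most likely to fail**

Step 3 is the riskiest. The Z-aryl group must stay Z in the allyl anion and sit axial in the chair, where it is crowded by the inside carbamoyloxy group. The fallback sets out from 1 and comes back at 8. Trans-reduction of 1 with NaAlH2(OCH2CH2OMe)2 gives (E)-3-(4-methoxyphenyl)prop-2-en-1-ol F1, and carbamoylation with 2 and NaH gives (E)-3-(4-methoxyphenyl)prop-2-en-1-yl N,N-diisopropylcarbamate F2. Treatment with n-BuLi and sparteine (the enantiomer that furnishes the drawn configuration) gives the (S)-α-lithio derivative F3 (not isolated), which Bu3SnCl traps at the α-carbon with inversion as (1R,2E)-3-(4-methoxyphenyl)-1-(tributylstannyl)prop-2-en-1-yl N,N-diisopropylcarbamate F4. F4 and 5 with BF3·OEt2 in CH2Cl2 at −78 °C react through an open, antiperiplanar SE2' transition state anti to tin. In that mode (E)-γ-substituted α-oxygenated allylstannanes give syn adducts with Z-enol ethers, so 8 is reached without the Z-olefin or the chair transition state.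

Step 4 may fail in face selectivity of the epoxidation, with Baeyer–Villiger oxidation or over-reduction of the aryl ketone as lesser risks. The fallback sets out from 11 and comes back at 12. If 11 is obtained mixed with its alcohol epimer (3,4-dimethoxyphenyl)[(2S,3R,4R)-4-hydroxy-3-(4-methoxyphenyl)oxolan-2-yl]methanone F5, the mixture is not separated. Dess–Martin periodinane converts both into the single diketone (4S,5S)-5-(3,4-dimethoxybenzoyl)-4-(4-methoxyphenyl)oxolan-3-one F6. Zn(BH4)2 at −78 °C then reduces the ring ketone from the face opposite the two cis substituents and the aryl ketone under chelation, giving 12 directly. The C3 configuration is thus set by ring-controlled hydride delivery instead of acyclic direction; the diketone must be reduced at once because its aryl-bearing carbon can epimerise.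

Step 5 may give the threo carbinol if open-chain (Felkin) attack competes with the zinc chelate, and the ketone α-carbon can epimerise. The fallback sets out from 11, comes back at 12 and makes no new compound. The reduction is done by catalyst-controlled asymmetric transfer hydrogenation with RuCl(p-cymene)[(S,S)-TsDPEN] in HCO2H/Et3N, so the carbinol configuration is fixed by the catalyst and not by the substrate.

**Further compounds**
F1 | step 3 | (E)-3-(4-methoxyphenyl)prop-2-en-1-ol | OC/C=C/c1ccc(OC)cc1
F2 | step 3 | (E)-3-(4-methoxyphenyl)prop-2-en-1-yl N,N-diisopropylcarbamate | CC(C)N(C(C)C)C(=O)OC/C=C/c1ccc(OC)cc1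
F3 | step 3 | (S)-[(E)-1-(N,N-diisopropylcarbamoyloxy)-3-(4-methoxyphenyl)prop-2-en-1-yl]lithium, lithium carrying sparteine | [Li][C@H](OC(=O)N(C(C)C)C(C)C)/C=C/c1ccc(OC)cc1
F4 | step 3 | (1R,2E)-3-(4-methoxyphenyl)-1-(tributylstannyl)prop-2-en-1-yl N,N-diisopropylcarbamate | CCCC[Sn](CCCC)(CCCC)[C@@H](OC(=O)N(C(C)C)C(C)C)/C=C/c1ccc(OC)cc1
F5 | step 4 | (3,4-dimethoxyphenyl)[(2S,3R,4R)-4-hydroxy-3-(4-methoxyphenyl)oxolan-2-yl]methanone | COc1ccc([C@H]2[C@@H](C(=O)c3ccc(OC)c(OC)c3)OC[C@@H]2O)cc1
F6 | step 4 | (4S,5S)-5-(3,4-dimethoxybenzoyl)-4-(4-methoxyphenyl)oxolan-3-one | COc1ccc([C@H]2[C@@H](C(=O)c3ccc(OC)c(OC)c3)OCC2=O)cc1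
F0 | step 5 | none | none
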